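**Retrosynthetic overview**
1. Target 20 ⇒ bis(silyl ketal) 18 ⇒ bis(3-silyloxy-2-methylbenzofuran) 16. The C2/C2' hemiketal oxygens come from an enantioselective Rubottom oxidation, the C3/C3' carbonyls from epoxidation and hydride shift on the bis(2-methylbenzofuran) 13, and the C6/C6' phenols travel as benzyl ethers.
2. Key disconnection, both halves at once: C3–C3a and O1–C2 of each furan ring, back to the bis(aryl propargyl ether) 11. It rests on this feature: in each benzofuranone (O1, C2, C3, C3a, C4–C7, C7a) the chain O1–C2(CH3)–C3 bonded to C3a is a propargyl ether read backwards, and C3a is the only unsubstituted carbon ortho to the C7a oxygen (C7 holds the biaryl bond, the para carbon C5 a methoxy group).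
3. 11 ⇒ 2,2'-biphenol 9 ⇒ dialdehyde 7 (Dakin-type excision of two carbonyl carbons) ⇒ ellagic acid 1. Ellagic acid supplies the C7–C7' bond and all six ring oxygens already differentiated: its free phenols become the methoxy groups and its lactone oxygens become the C6/C6' phenols.
4. Ring order: both benzene rings and the bond between them come from 1; the two furan rings are closed together in step 7; no ring is formed afterwards.

Key step: step 7

Remark 1: the target structure defines C2 and C2' (both R) but not the C7–C7' axis; with four oxygen ortho substituents, two of them tied back in five-membered rings, the axis is taken as not needing separate control.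
Remark 2: the α-keto hemiketal centres are taken to keep their configuration as long as the C2 oxygen is never a free alkoxide (which would open to the 1,2-diketone); it is therefore carried as a silyl ether and released on the acid side, and the last step is neutral.

**Route**

Step 1
Reactants: 1 ellagic acid (dried); 2 dimethyl sulfate
Product: 3 3,3',4,4'-tetra-O-methylellagic acid
Conditions: Me2SO4 (6 equiv), anhydrous K2CO3, DMF, 60 °C
Reagents that add atoms: dimethyl sulfate COS(=O)(=O)OC
Why: Williamson-type O-methylation of the four free phenols; under anhydrous carbonate the two aryl lactones should stay closed, which keeps the two lactone oxygens distinct from the methoxy groups.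

Step 2
Reactants: 3 3,3',4,4'-tetra-O-methylellagic acid
Product: 4 6,6'-bis(hydroxymethyl)-3,3',4,4'-tetramethoxybiphenyl-2,2'-diol
Conditions: LiAlH4, THF, reflux; Rochelle salt work-up
Reagents that add atoms: none
Why: Hydride reduction of the two aryl lactones (activated esters) turns each carbonyl carbon into a benzylic alcohol and frees the lactone oxygen as a phenol on the other ring.

Step 3
Reactants: 4 6,6'-bis(hydroxymethyl)-3,3',4,4'-tetramethoxybiphenyl-2,2'-diol; 5 benzyl bromide
Product: 6 [2,2'-bis(benzyloxy)-3,3',4,4'-tetramethoxybiphenyl-6,6'-diyl]dimethanol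
Conditions: BnBr (2.3 equiv), K2CO3, DMF, 50 °C
Reagents that add atoms: benzyl bromide BrCc1ccccc1
Why: Williamson etherification under weak base, in which only the phenols are deprotonated by K2CO3 so the benzylic alcohols should remain free.

Step 4
Reactants: 6 [2,2'-bis(benzyloxy)-3,3',4,4'-tetramethoxybiphenyl-6,6'-diyl]dimethanol
Product: 7 6,6'-bis(benzyloxy)-4,4',5,5'-tetramethoxybiphenyl-2,2'-dicarbaldehyde
Conditions: (COCl)2, DMSO, CH2Cl2, −78 °C; then Et3N, −78 °C → 0 °C
Reagents that add atoms: none
Why: Swern oxidation activates both benzylic alcohols as alkoxysulfonium ions before base is added, which avoids the seven-membered lactol and lactone that a stepwise oxidant can form from a 2,2'-bis(hydroxymethyl)biaryl.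

Step 5
Reactants: 7 6,6'-bis(benzyloxy)-4,4',5,5'-tetramethoxybiphenyl-2,2'-dicarbaldehyde
Product: 9 6,6'-bis(benzyloxy)-4,4',5,5'-tetramethoxybiphenyl-2,2'-diol, via bis(aryl formate) 8 (not isolated)
Conditions: mCPBA (3 equiv), CH2Cl2, 0 °C → rt; aqueous NaHCO3/Na2S2O3 wash; then K2CO3 (cat.), MeOH, 0 °C, argon
Reagents that add atoms: 3-chloroperoxybenzoic acid O=C(OO)c1cccc(Cl)c1
Why: Baeyer–Villiger (Dakin-type) oxidation, in which the electron-rich aryl group (methoxy para to the formyl carbon) should migrate in preference to hydride in the Criegee adduct, followed by methanolysis of the aryl formates.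

Step 6
Reactants: 9 6,6'-bis(benzyloxy)-4,4',5,5'-tetramethoxybiphenyl-2,2'-diol; 10 propargyl bromide
Product: 11 2,2'-bis(benzyloxy)-3,3',4,4'-tetramethoxy-6,6'-bis(prop-2-ynyloxy)biphenyl
Conditions: propargyl bromide (2.5 equiv), K2CO3, DMF, rt, argon
Reagents that add atoms: propargyl bromide C#CCBr
Why: Williamson etherification (SN2) of the two phenoxides with a primary propargylic bromide, run under argon because the trialkoxyphenol is air-sensitive.

Step 7
Reactants: 11 2,2'-bis(benzyloxy)-3,3',4,4'-tetramethoxy-6,6'-bis(prop-2-ynyloxy)biphenyl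
Product: 13 6,6'-bis(benzyloxy)-4,4',5,5'-tetramethoxy-2,2'-dimethyl-7,7'-bibenzofuran, via bis(2-allenylphenol) 12 (not isolated)
Conditions: CsF (6 equiv), PhNEt2, 200–215 °C, argon
Reagents that add atoms: none
Why: Each aryl propargyl ether should undergo an aromatic propargyl Claisen rearrangement, in which the O–CH2 bond breaks while the terminal alkyne carbon (future C3) bonds to the only free ortho carbon (future C3a), giving a 6-allenylcyclohexa-2,4-dienone. CsF removes the ring proton of this dienone or of its phenol tautomer, so that the 2-allenylphenoxide 12 forms before the neutral phenol can undergo the 1,5-hydrogen shift and 6π oxa-electrocyclisation that lead to a 2H-chromene. The phenoxide oxygen then adds to the central allene carbon (future C2) in a 5-exo-dig closure across the C2=CH2 π bond, which lies outside the new ring, and protonation of the terminal carbon gives the C2 methyl group and the aromatic furan; the same closure occurs on each half, so both furan rings form in this mode. The closest known reaction type is the CsF-mediated Claisen rearrangement of aryl propargyl ethers to 2-methylbenzofurans in hot N,N-diethylaniline. No stereocentre is formed; regioselectivity is secured because the other ortho carbon carries the biaryl bond and the para carbon a methoxy group, so migration toward them is reversible and unproductive, and chemoselectivity for furan over chromene rests on the fluoride base. The benzyl and methyl aryl ethers are expected to tolerate the conditions.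

Step 8
Reactants: 13 6,6'-bis(benzyloxy)-4,4',5,5'-tetramethoxy-2,2'-dimethyl-7,7'-bibenzofuran
Product: 15 6,6'-bis(benzyloxy)-4,4',5,5'-tetramethoxy-2,2'-dimethyl-7,7'-bibenzofuran-3,3'(2H,2'H)-dione (C2/C2' epimer mixture), via bis(2,3-epoxide) 14 (not isolated)
Conditions: DMDO (2.1 equiv, acetone solution), CH2Cl2, −78 °C → 20 °C, argon
Reagents that add atoms: dimethyldioxirane CC1(C)OO1
Why: Epoxidation of the electron-rich furan C2=C3 bond, then Meinwald-type rearrangement in which the oxirane opens to the O1-stabilised C2 oxocarbenium ion and the C3 hydrogen shifts to C2 (or is lost to give the 3-hydroxybenzofuran tautomer), leaving the C3 ketone; the C2 centres form unselectively and are erased in step 9.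

Step 9
Reactants: 15 6,6'-bis(benzyloxy)-4,4',5,5'-tetramethoxy-2,2'-dimethyl-7,7'-bibenzofuran-3,3'(2H,2'H)-dione
Product: 16 6,6'-bis(benzyloxy)-3,3'-bis(tert-butyldimethylsilyloxy)-4,4',5,5'-tetramethoxy-2,2'-dimethyl-7,7'-bibenzofuran
Conditions: TBSOTf (2.5 equiv), Et3N (4 equiv), CH2Cl2, 0 °C, argon
Reagents that add atoms: tert-butyldimethylsilyl triflate CC(C)(C)[Si](C)(C)OS(=O)(=O)C(F)(F)F
Why: Soft enolisation (silyl triflate and amine), in which O-silylation and loss of the acidic C2 proton are driven by formation of the aromatic 3-silyloxybenzofuran.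

Step 10
Reactants: 16 6,6'-bis(benzyloxy)-3,3'-bis(tert-butyldimethylsilyloxy)-4,4',5,5'-tetramethoxy-2,2'-dimethyl-7,7'-bibenzofuran
Product: 18 (2S,2'S)-6,6'-bis(benzyloxy)-2,2'-bis(tert-butyldimethylsilyloxy)-4,4',5,5'-tetramethoxy-2,2'-dimethyl-7,7'-bibenzofuran-3,3'(2H,2'H)-dione, via bis(silyloxy epoxide) 17 (not isolated)
Conditions: (S,S)-[N,N'-bis(3,5-di-tert-butylsalicylidene)cyclohexane-1,2-diaminato]MnCl (10 mol%), 4-phenylpyridine N-oxide, PhIO (2.4 equiv), 4 Å MS, CH2Cl2, −20 °C
Reagents that add atoms: iodosylbenzene O=Ic1ccccc1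
Why: Proposed new method: an enantioselective Rubottom oxidation has not been shown on a fully substituted 3-silyloxybenzofuran, but the oxomanganese(salen) species should transfer oxygen side-on to the electron-rich C2=C3 bond as in the Jacobsen–Katsuki epoxidation of indene and of tetrasubstituted chromenes and in the Mn(salen)-catalysed oxidation of silyl enol ethers of aryl ketones (the closest known reaction types), the indene model for the (S,S)-complex placing the oxygen on the Si face of C2 (priorities O1 > C3 > CH3) in each half, after which the silyloxy oxirane 17 opens to the C3 silyloxycarbenium ion and the silyl group shifts from the C3 oxygen to the C2 oxygen, so that the C2–O bond made in the face-selective event is kept, C2 is never a free alkoxide, and both new stereocentres (2S,2'S as silyl ketals) are set by the catalyst.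

Step 11
Reactants: 18 (2S,2'S)-bis(silyl ketal)
Product: 19 (2R,2'R)-6,6'-bis(benzyloxy)-2,2'-dihydroxy-4,4',5,5'-tetramethoxy-2,2'-dimethyl-7,7'-bibenzofuran-3,3'(2H,2'H)-dione
Conditions: HF·pyridine, pyridine, THF, 0 °C → rt
Reagents that add atoms: none
Why: Fluoride-mediated Si–O cleavage on the acid side releases the hemiketal as the neutral OH and not as the alkoxide; no bond to C2 is broken, and the descriptor changes from S to R only because OH ranks below the ring oxygen whereas OSi ranked above it.

Step 12
Reactants: 19 (2R,2'R)-bis(hemiketal) bis(benzyl ether)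
Product: 20 (2R,2'R)-2,2',6,6'-tetrahydroxy-4,4',5,5'-tetramethoxy-2,2'-dimethyl-7,7'-bibenzofuran-3,3'(2H,2'H)-dione (target)
Conditions: H2 (1 atm), 10% Pd/C, EtOAc, rt; filtration and evaporation
Reagents that add atoms: none
Why: Heterogeneous hydrogenolysis of the two aryl benzyl ethers under neutral conditions, which should leave the electron-rich aryl ketones and the hemiketal centres untouched and gives only toluene beside the product.

**Compound list**
1 | ellagic acid | O=C1Oc2c(O)c(O)cc3C(=O)Oc4c(O)c(O)cc1c4c23 | starting material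
2 | dimethyl sulfate | COS(=O)(=O)OC | starting material
3 | 3,3',4,4'-tetra-O-methylellagic acid | O=C1Oc2c(OC)c(OC)cc3C(=O)Oc4c(OC)c(OC)cc1c4c23 | intermediate
4 | 6,6'-bis(hydroxymethyl)-3,3',4,4'-tetramethoxybiphenyl-2,2'-diol | OCc1cc(OC)c(OC)c(O)c1-c1c(O)c(OC)c(OC)cc1CO | intermediate
5 | benzyl bromide | BrCc1ccccc1 | starting material
6 | [2,2'-bis(benzyloxy)-3,3',4,4'-tetramethoxybiphenyl-6,6'-diyl]dimethanol | OCc1cc(OC)c(OC)c(OCc2ccccc2)c1-c1c(OCc2ccccc2)c(OC)c(OC)cc1CO | intermediate
7 | 6,6'-bis(benzyloxy)-4,4',5,5'-tetramethoxybiphenyl-2,2'-dicarbaldehyde | O=Cc1cc(OC)c(OC)c(OCc2ccccc2)c1-c1c(OCc2ccccc2)c(OC)c(OC)cc1C=O | intermediate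
8 | 6,6'-bis(benzyloxy)-4,4',5,5'-tetramethoxybiphenyl-2,2'-diyl diformate (not isolated) | O=COc1cc(OC)c(OC)c(OCc2ccccc2)c1-c1c(OCc2ccccc2)c(OC)c(OC)cc1OC=O | intermediate
9 | 6,6'-bis(benzyloxy)-4,4',5,5'-tetramethoxybiphenyl-2,2'-diol | Oc1cc(OC)c(OC)c(OCc2ccccc2)c1-c1c(OCc2ccccc2)c(OC)c(OC)cc1O | intermediate
10 | propargyl bromide (3-bromoprop-1-yne) | C#CCBr | starting material
11 | 2,2'-bis(benzyloxy)-3,3',4,4'-tetramethoxy-6,6'-bis(prop-2-ynyloxy)biphenyl | C#CCOc1cc(OC)c(OC)c(OCc2ccccc2)c1-c1c(OCC#C)cc(OC)c(OC)c1OCc1ccccc1 | intermediate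
12 | 6,6'-bis(benzyloxy)-4,4',5,5'-tetramethoxy-3,3'-di(propa-1,2-dienyl)biphenyl-2,2'-diol, present as its caesium phenoxide (not isolated) | C=C=Cc1c(O)c(-c2c(O)c(C=C=C)c(OC)c(OC)c2OCc2ccccc2)c(OCc2ccccc2)c(OC)c1OC | intermediate
13 | 6,6'-bis(benzyloxy)-4,4',5,5'-tetramethoxy-2,2'-dimethyl-7,7'-bibenzofuran | Cc1cc2c(OC)c(OC)c(OCc3ccccc3)c(-c3c(OCc4ccccc4)c(OC)c(OC)c4cc(C)oc34)c2o1 | intermediate
14 | 6,6'-bis(benzyloxy)-2,3:2',3'-diepoxy-4,4',5,5'-tetramethoxy-2,2'-dimethyl-2,2',3,3'-tetrahydro-7,7'-bibenzofuran, stereoisomer mixture (not isolated) | CC12OC1c1c(OC)c(OC)c(OCc3ccccc3)c(-c3c(OCc4ccccc4)c(OC)c(OC)c4c3OC3(C)OC43)c1O2 | intermediate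
15 | 6,6'-bis(benzyloxy)-4,4',5,5'-tetramethoxy-2,2'-dimethyl-7,7'-bibenzofuran-3,3'(2H,2'H)-dione, C2/C2' epimer mixture | CC1Oc2c(-c3c(OCc4ccccc4)c(OC)c(OC)c4c3OC(C)C4=O)c(OCc3ccccc3)c(OC)c(OC)c2C1=O | intermediate
16 | 6,6'-bis(benzyloxy)-3,3'-bis(tert-butyldimethylsilyloxy)-4,4',5,5'-tetramethoxy-2,2'-dimethyl-7,7'-bibenzofuran | Cc1oc2c(-c3c(OCc4ccccc4)c(OC)c(OC)c4c(O[Si](C)(C)C(C)(C)C)c(C)oc34)c(OCc3ccccc3)c(OC)c(OC)c2c1O[Si](C)(C)C(C)(C)C | intermediate
17 | (2S,3R,2'S,3'R)-6,6'-bis(benzyloxy)-3,3'-bis(tert-butyldimethylsilyloxy)-2,3:2',3'-diepoxy-4,4',5,5'-tetramethoxy-2,2'-dimethyl-2,2',3,3'-tetrahydro-7,7'-bibenzofuran (not isolated) | COc1c(OCc4ccccc4)c(-c2c(OCc4ccccc4)c(OC)c(OC)c3c2O[C@@]4(C)O[C@@]34O[Si](C)(C)C(C)(C)C)c2c(c1OC)[C@]3(O[Si](C)(C)C(C)(C)C)O[C@]3(C)O2 | intermediate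
18 | (2S,2'S)-6,6'-bis(benzyloxy)-2,2'-bis(tert-butyldimethylsilyloxy)-4,4',5,5'-tetramethoxy-2,2'-dimethyl-7,7'-bibenzofuran-3,3'(2H,2'H)-dione | COc1c(OCc4ccccc4)c(-c2c(OCc4ccccc4)c(OC)c(OC)c3c2O[C@@](C)(O[Si](C)(C)C(C)(C)C)C3=O)c2c(c1OC)C(=O)[C@](C)(O[Si](C)(C)C(C)(C)C)O2 | intermediate
19 | (2R,2'R)-6,6'-bis(benzyloxy)-2,2'-dihydroxy-4,4',5,5'-tetramethoxy-2,2'-dimethyl-7,7'-bibenzofuran-3,3'(2H,2'H)-dione | COc1c(OCc4ccccc4)c(-c2c(OCc4ccccc4)c(OC)c(OC)c3c2O[C@@](C)(O)C3=O)c2c(c1OC)C(=O)[C@](C)(O)O2 | intermediate
20 | (2R,2'R)-2,2',6,6'-tetrahydroxy-4,4',5,5'-tetramethoxy-2,2'-dimethyl-7,7'-bibenzofuran-3,3'(2H,2'H)-dione | COc1c(O)c(-c2c(O)c(OC)c(OC)c3c2O[C@@](C)(O)C3=O)c2c(c1OC)C(=O)[C@](C)(O)O2 | target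

**Totals**
Total step count: 12. Longest linear sequence: 12 steps, from ellagic acid 1 to 20.

**Steps most likely to fail**

Step 10 (proposed new method). Oxygen transfer may occur with low or reversed facial preference, because both olefin carbons are fully substituted and the ring is flat. The silyl group may also be lost to adventitious water before it can shift to the C2 oxygen. If only the sense is reversed, the (R,R)-complex is used in the same step. Because the two halves are oxidised independently, mismatched events should end up mainly in the (2R,2'S) diastereomer, which is separable on silica. The fallback gives up catalyst control and uses known chemistry. It sets out from 16: a non-selective Rubottom oxidation with dimethyldioxirane (acetone/CH2Cl2, −78 °C) should give the stereoisomer mixture of the bis(silyl ketal) F1. The (2R,2'S) diastereomer is removed by chromatography on silica, and the remaining enantiomer pair is resolved by preparative HPLC on a chiral stationary phase (cellulose tris(3,5-dimethylphenylcarbamate)). The (2S,2'S) isomer returns to the route at 18.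

Step 8. The oxirane may open toward the C3 benzylic cation, which the C4, C6 and C7a oxygens stabilise, instead of the C2 oxocarbenium ion. That would lead to methyl migration (a lactone) or to an ortho-quinone methide that adds nucleophiles or dimerises. The enolisable ketone may also be oxidised a second time, unselectively, at C2. The fallback sets out from 13 and puts the C3 oxygen in by substitution instead of epoxidation. Electrophilic bromination at the only free ring position (NBS, MeCN, 0 °C, dark) should give the 3,3'-dibromo-bibenzofuran F2. Miyaura borylation (B2pin2, Pd(OAc)2, SPhos, KOAc, dioxane, 90 °C) should give the 3,3'-bis(pinacol boronate) F3. Oxidation with NaBO3·4H2O (THF/H2O, rt, argon) should give the 3-hydroxybenzofuran, which tautomerises to the ketone and returns to the route at 15.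

Step 7. The second cascade may lag behind the first, so that half-cyclised material is held at 200 °C and decomposes. Slow deprotonation may let the allenyl phenol divert through the 1,5-hydrogen shift and 6π closure to 2H-chromenes. Benzyl groups may migrate or be lost thermally. The fallback sets out from 9 and makes the same bonds in separate, milder operations. O-Allylation (allyl bromide, K2CO3, DMF) should give the 2,2'-bis(allyloxy)biphenyl F4. Aromatic Claisen rearrangement (PhNEt2, 190 °C), to the same single free ortho carbon, should give the 3,3'-diallylbiphenyl-2,2'-diol F5. Wacker-type oxidative cyclisation (PdCl2(MeCN)2 as the divalent palladium catalyst, 1,4-benzoquinone, dioxane, 60 °C) with double-bond migration into the ring should give the bis(2-methylbenzofuran), which returns to the route at 13.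

**Further compounds**
F1 | step 10 | 6,6'-bis(benzyloxy)-2,2'-bis(tert-butyldimethylsilyloxy)-4,4',5,5'-tetramethoxy-2,2'-dimethyl-7,7'-bibenzofuran-3,3'(2H,2'H)-dione, mixture of C2/C2' stereoisomers | COc1c(OCc4ccccc4)c(-c2c(OCc4ccccc4)c(OC)c(OC)c3c2OC(C)(O[Si](C)(C)C(C)(C)C)C3=O)c2c(c1OC)C(=O)C(C)(O[Si](C)(C)C(C)(C)C)O2
F2 | step 8 | 6,6'-bis(benzyloxy)-3,3'-dibromo-4,4',5,5'-tetramethoxy-2,2'-dimethyl-7,7'-bibenzofuran | Cc1oc2c(-c3c(OCc4ccccc4)c(OC)c(OC)c4c(Br)c(C)oc34)c(OCc3ccccc3)c(OC)c(OC)c2c1Br
F3 | step 8 | 6,6'-bis(benzyloxy)-4,4',5,5'-tetramethoxy-2,2'-dimethyl-3,3'-bis(4,4,5,5-tetramethyl-1,3,2-dioxaborolan-2-yl)-7,7'-bibenzofuran | Cc1oc2c(-c3c(OCc4ccccc4)c(OC)c(OC)c4c(B5OC(C)(C)C(C)(C)O5)c(C)oc34)c(OCc3ccccc3)c(OC)c(OC)c2c1B1OC(C)(C)C(C)(C)O1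
F4 | step 7 | 2,2'-bis(allyloxy)-6,6'-bis(benzyloxy)-4,4',5,5'-tetramethoxybiphenyl | C=CCOc1cc(OC)c(OC)c(OCc2ccccc2)c1-c1c(OCC=C)cc(OC)c(OC)c1OCc1ccccc1
F5 | step 7 | 3,3'-diallyl-6,6'-bis(benzyloxy)-4,4',5,5'-tetramethoxybiphenyl-2,2'-diol | C=CCc1c(O)c(-c2c(O)c(CC=C)c(OC)c(OC)c2OCc2ccccc2)c(OCc2ccccc2)c(OC)c1OC
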